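## Retrosynthetic overview
- The last bond made is the side-chain CH2–O ether. The target is disconnected to 3-methylluteolin and prenol, joined through a vinylogous para-quinone methide formed by oxidising the ring B catechol.
- 3-Methylluteolin comes from a 2-methyl-1,3-diketone by O1–C2 cyclodehydration (ring C) and cleavage of two O-methyl groups in the same pot.
- The diketone comes from C-acylation of flopropione with 3,4-dimethoxybenzoyl chloride.
- Rings A and B are bought intact. Ring C is the only ring formed (step 2), and the prenyl ether is installed last on the unprotected tetraphenol.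

Assumption: the target has no stereocentre and no stereogenic double bond (the prenyl alkene carries two identical methyl groups). The achiral compound itself therefore meets the stereochemical requirement.

## Route

Step 1
Reactants: 1 flopropione [1-(2,4,6-trihydroxyphenyl)propan-1-one]; 2 3,4-dimethoxybenzoyl chloride
Product: 4 1-(3,4-dimethoxyphenyl)-2-methyl-3-(2,4,6-trihydroxyphenyl)propane-1,3-dione (racemic), via tetralithium enolate 3 (not isolated)
Conditions: LiN(SiMe3)2 (5.0 equiv), THF, −78 → −10 °C; then 2 (1.0 equiv), −78 °C → rt; 1 M HCl quench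
Reagents that add atoms: 3,4-dimethoxybenzoyl chloride (2), COc1ccc(C(=O)Cl)cc1OC
Why: This is a Claisen-type C-acylation of a ketone enolate (the direct polyanion variant of the Baker–Venkataraman flavone synthesis), in which the carbon enolate is the most nucleophilic site of 3, any ortho O-aroylation is funnelled to the same diketone by base-induced O-to-C acyl shift, and the new methine stereocentre forms racemic, is enolisable and is erased in step 2.

Step 2
Reactants: 4 1-(3,4-dimethoxyphenyl)-2-methyl-3-(2,4,6-trihydroxyphenyl)propane-1,3-dione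
Product: 6 3-methylluteolin [2-(3,4-dihydroxyphenyl)-5,7-dihydroxy-3-methyl-4H-chromen-4-one], via dimethoxyflavone 5 (not isolated)
Conditions: 48% aq. HBr/AcOH (1:1), reflux, 16 h, Ar
Reagents that add atoms: none
Why: Acid-catalysed cyclodehydration of the ortho-hydroxyaryl 1,3-diketone closes ring C through the O1–C2 bond to give 5, and hot HBr then cleaves both aryl methyl ethers by SN2 attack of bromide (Zeisel-type dealkylation), the flavone core being inert to these classical conditions, any Wessely–Moser ring opening being degenerate on the symmetric ring A, and the racemic methine carbon becoming sp2.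

Step 3
Reactants: 6 3-methylluteolin; 7 prenol (3-methylbut-2-en-1-ol)
Product: 10 ophioglonol prenyl ether [2-(3,4-dihydroxyphenyl)-5,7-dihydroxy-3-{[(3-methylbut-2-en-1-yl)oxy]methyl}-4H-chromen-4-one], via ortho-quinone 8 (not isolated), via vinylogous quinone methide 9 (not isolated)
Conditions: Ag2O (0.95–1.0 equiv, in portions), 2,6-lutidine (20 mol%), 4 Å MS, prenol/THF (1:1, 0.02 M in 6), 0 °C → rt, dark, Ar
Reagents that add atoms: prenol (7), CC(C)=CCO
Why: Proposed new method: Ag2O oxidises the ring B catechol to ortho-quinone 8, whose C3-methyl protons are vinylogously acidified through C2=C3, so lutidine-mediated prototropy gives the 2-hydroxy-para-quinone methide 9 extended by an exocyclic C3=CH2 that is both the terminus of the quinone methide and the beta carbon of the C4 enone, and prenol in large excess adds there in a 1,8 sense to form the CH2–O bond because only this regiochemistry restores both the catechol and the aromatic chromone (a 1,6-adduct at C2 is a labile ketal that reverts to 9), with no stereocentre formed; the closest known reaction types are the ortho-quinone to quinone methide tautomerisation of 4-alkylcatechols with benzylic capture of alcohols, and the Ag2O oxidation of 4-allyl- or 4-propenylphenols to vinyl quinone methides that take up alcohols by 1,8-addition, neither of which has been shown across a flavone C2=C3 bond onto a 3-methyl group.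

## Compound list
1 | flopropione, 1-(2,4,6-trihydroxyphenyl)propan-1-one | CCC(=O)c1c(O)cc(O)cc1O | starting material
2 | 3,4-dimethoxybenzoyl chloride | COc1ccc(C(=O)Cl)cc1OC | starting material
3 | tetralithium salt of flopropione, tris-phenoxide (Z)-enolate (geometry without consequence) | [Li+].[Li+].[Li+].[Li+].C/C=C(\[O-])c1c([O-])cc([O-])cc1[O-] | intermediate
4 | 1-(3,4-dimethoxyphenyl)-2-methyl-3-(2,4,6-trihydroxyphenyl)propane-1,3-dione (racemic, configurationally labile) | COc1ccc(C(=O)C(C)C(=O)c2c(O)cc(O)cc2O)cc1OC | intermediate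
5 | 2-(3,4-dimethoxyphenyl)-5,7-dihydroxy-3-methyl-4H-chromen-4-one | COc1ccc(-c2oc3cc(O)cc(O)c3c(=O)c2C)cc1OC | intermediate
6 | 3-methylluteolin, 2-(3,4-dihydroxyphenyl)-5,7-dihydroxy-3-methyl-4H-chromen-4-one | Cc1c(-c2ccc(O)c(O)c2)oc2cc(O)cc(O)c2c1=O | intermediate
7 | prenol, 3-methylbut-2-en-1-ol | CC(C)=CCO | starting material
8 | 4-(5,7-dihydroxy-3-methyl-4-oxo-4H-chromen-2-yl)cyclohexa-3,5-diene-1,2-dione | Cc1c(C2=CC(=O)C(=O)C=C2)oc2cc(O)cc(O)c2c1=O | intermediate
9 | (2Z)-5,7-dihydroxy-2-(3-hydroxy-4-oxocyclohexa-2,5-dien-1-ylidene)-3-methylidene-2,3-dihydro-4H-chromen-4-one (Z drawn; both geometries give the same product) | C=C1C(=O)c2c(O)cc(O)cc2O/C1=C3/C=CC(=O)C(O)=C3 | intermediate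
10 | ophioglonol prenyl ether | CC(C)=CCOCc1c(-c2ccc(O)c(O)c2)oc2cc(O)cc(O)c2c1=O | target

## Step count and risks
Total step count: 3. Longest linear sequence: 3.

**Step 3 (proposed new step) is the most likely to fail.**
- Product 10 is itself a catechol and can be oxidised again.
- Tautomerisation of 8 may be slower than its oligomerisation or than ring addition of nucleophiles.
- The water formed can compete with prenol as the nucleophile.

The fallback uses known chemistry, sets out from 6 and comes back at 10. Peracetylation (Ac2O, pyridine, cat. DMAP, rt) gives 3-methylluteolin tetraacetate F1. Wohl–Ziegler bromination (NBS, AIBN, PhCF3, reflux) of the only allylic/benzylic methyl group gives the 3-(bromomethyl)flavone tetraacetate F2. Silver-assisted substitution with prenol 7 (Ag2O, 4 Å MS, CH2Cl2, rt, dark) gives ophioglonol prenyl ether tetraacetate F3. Transesterification (cat. K2CO3, MeOH, 0 °C) then releases 10.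

**Step 1 is the second risk.** The tetralithium salt 3 may be poorly soluble, the alpha-methyl enolate is hindered, and O-acylation may compete. The fallback replaces intermolecular C-acylation by an intramolecular acyl transfer. It sets out from 1 and comes back at 6. Exhaustive O-aroylation with 2 (3.3 equiv, K2CO3, acetone, reflux) gives 2-propanoylbenzene-1,3,5-triyl tris(3,4-dimethoxybenzoate) F4. Baker–Venkataraman rearrangement (KOH, pyridine, 50 °C) gives the diketone bis-ester F5. Refluxing F5 in 48% HBr/AcOH cyclises it, cleaves the two esters and removes all methyl groups in one operation, giving 6.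

**Step 2 is the third risk.** The hindered diketone may undergo retro-Claisen cleavage, or demethylation may be incomplete, in hot HBr. The fallback changes the protecting-group strategy so that no strong-acid dealkylation is needed. It sets out from 1 and comes back at 6. Commercial 3,4-bis(benzyloxy)benzoic acid is converted with (COCl)2 and cat. DMF in CH2Cl2 into 3,4-bis(benzyloxy)benzoyl chloride F6. F6 acylates enolate 3 (generated from 1 as in step 1) to give the dibenzyl diketone F7. Mild cyclodehydration (p-TsOH 10 mol%, toluene, 90 °C) gives the dibenzyloxyflavone F8. Hydrogenolysis (H2 1 atm, Pd/C, EtOAc/MeOH, rt) then gives 6.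

## Further compounds
F1 | step 3 | 3-methylluteolin tetraacetate, 2-[3,4-bis(acetyloxy)phenyl]-3-methyl-4-oxo-4H-chromene-5,7-diyl diacetate | CC(=O)Oc1cc(OC(C)=O)c2c(=O)c(C)c(-c3ccc(OC(C)=O)c(OC(C)=O)c3)oc2c1
F2 | step 3 | 2-[3,4-bis(acetyloxy)phenyl]-3-(bromomethyl)-4-oxo-4H-chromene-5,7-diyl diacetate | CC(=O)Oc1cc(OC(C)=O)c2c(=O)c(CBr)c(-c3ccc(OC(C)=O)c(OC(C)=O)c3)oc2c1
F3 | step 3 | ophioglonol prenyl ether tetraacetate | CC(C)=CCOCc1c(-c2ccc(OC(C)=O)c(OC(C)=O)c2)oc2cc(OC(C)=O)cc(OC(C)=O)c2c1=O
F4 | step 1 | 2-propanoylbenzene-1,3,5-triyl tris(3,4-dimethoxybenzoate) | CCC(=O)c1c(OC(=O)c2ccc(OC)c(OC)c2)cc(OC(=O)c2ccc(OC)c(OC)c2)cc1OC(=O)c1ccc(OC)c(OC)c1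
F5 | step 1 | 4-[3-(3,4-dimethoxyphenyl)-2-methyl-3-oxopropanoyl]-5-hydroxybenzene-1,3-diyl bis(3,4-dimethoxybenzoate) (racemic) | COc1ccc(C(=O)C(C)C(=O)c2c(O)cc(OC(=O)c3ccc(OC)c(OC)c3)cc2OC(=O)c2ccc(OC)c(OC)c2)cc1OC
F6 | step 2 | 3,4-bis(benzyloxy)benzoyl chloride | O=C(Cl)c1ccc(OCc2ccccc2)c(OCc2ccccc2)c1
F7 | step 2 | 1-[3,4-bis(benzyloxy)phenyl]-2-methyl-3-(2,4,6-trihydroxyphenyl)propane-1,3-dione (racemic) | CC(C(=O)c1ccc(OCc2ccccc2)c(OCc2ccccc2)c1)C(=O)c1c(O)cc(O)cc1O
F8 | step 2 | 2-[3,4-bis(benzyloxy)phenyl]-5,7-dihydroxy-3-methyl-4H-chromen-4-one | Cc1c(-c2ccc(OCc3ccccc3)c(OCc3ccccc3)c2)oc2cc(O)cc(O)c2c1=O
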